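**Retrosynthetic overview** (oxolane numbering: O1, C2 aryl, C3 CH2OH, C4 aroyl, C5 CH2)
- Endgame: the two phenols are freed last and the ketone is carried as a 1,3-dithiane. The oxolane, the only non-aromatic ring of the target, is closed at O1–C2 from an acyclic triol through the benzylic cation.
- Enabling feature: the ketone carbon on C4 and the hydroxymethyl carbon on C3 are 1,4-related (a γ-hydroxy ketone), and C5 and the hydroxymethyl carbon are oxygen-bearing carbons on the adjacent atoms C4 and C3. Joining these two carbons through one oxygen, with the hydroxymethyl carbon at carboxyl level and C5 at acetal level, gives a butenolide in which C4 is the β-carbon of a Michael acceptor.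
- Key disconnection: the ketone carbon–C4 bond, made with reversed polarity from a lithiated aryl dithiane and (5R)-menthyloxybutenolide. The resulting enolate takes up a second aryl aldehyde at C3 in the same flask, so three simple pieces give the whole carbon skeleton with C3 and C4 fixed.
- Stereochemical relay: the lactone ring is temporary. Its 3,4-trans pattern becomes the 3,4-cis pattern of the oxolane once LiAlH4 opens the lactone, expels menthol and erases the acetal stereocentre, and the ring is re-closed onto the benzylic carbon instead.
- Ring order: temporary γ-lactone (brought in with the butenolide, opened in step 5), then the oxolane (step 6). Both aryl units come from syringaldehyde.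

Key step: step 4

Remark 1: in names, Ar = 4-(benzyloxy)-3,5-dimethoxyphenyl; 5-hydroxyfuran-2(5H)-one is taken as purchasable (it is the dye-sensitised photooxygenation product of furfural).
Remark 2: the carbinol carbon made in the aldol event is carried as a mixture of epimers and drawn without configuration, because step 6 ionises it and sets it afresh.

**Step 1**
Reactants: 1 syringaldehyde
Product: 2 4-(benzyloxy)-3,5-dimethoxybenzaldehyde
Conditions: BnBr, K2CO3, DMF, 60 °C
Reagents that add atoms: benzyl bromide (BrCc1ccccc1)
Why: Williamson ether synthesis on the acidic, hindered phenol; the benzyl ether tolerates n-BuLi, LiAlH4, acid and MeI later on.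

**Step 2**
Reactants: 2 4-(benzyloxy)-3,5-dimethoxybenzaldehyde
Product: 3 2-Ar-1,3-dithiane
Conditions: HS(CH2)3SH, BF3·OEt2 (cat.), CH2Cl2, 0 °C to rt
Reagents that add atoms: propane-1,3-dithiol (SCCCS)
Why: Lewis-acid-catalysed dithioacetalisation of an aromatic aldehyde, which installs the group that later serves as umpolung handle, steric control element and ketone protection.

**Step 3**
Reactants: 4 5-hydroxyfuran-2(5H)-one; 5 (−)-menthol, (1R,2S,5R)
Product: 6 (5R)-5-[(1R,2S,5R)-menthyloxy]furan-2(5H)-one
Conditions: CSA (cat.), toluene, reflux (Dean–Stark); crystallisation from petroleum ether, mother liquor re-equilibrated with acid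
Reagents that add atoms: none
Why: acid-catalysed acetalisation of the lactol with the chiral-pool alcohol gives both C5 epimers, which interconvert through the oxocarbenium ion, and the well-crystallising (5R) epimer is collected, which sets the temporary acetal stereocentre.

**Step 4**
Reactants: 3 2-Ar-1,3-dithiane; 6 (5R)-5-menthyloxyfuran-2(5H)-one; 2 4-(benzyloxy)-3,5-dimethoxybenzaldehyde
Product: 9 (3S,4R,5R)-3-[Ar(hydroxy)methyl]-4-(2-Ar-1,3-dithian-2-yl)-5-[(1R,2S,5R)-menthyloxy]dihydrofuran-2(3H)-one (carbinol carbon epimeric), via 2-lithio-1,3-dithiane 7 (not isolated), via lactone lithium enolate 8 (not isolated)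
Conditions: n-BuLi (1.0 equiv), THF, −78 to −20 °C; then 6, THF, −78 °C; then 2, THF, −78 °C; AcOH, −78 °C
Reagents that add atoms: none
Why: n-BuLi removes the C2–H of 3 to give the sulfur- and aryl-stabilised carbanion 7 (Corey–Seebach umpolung of the aldehyde carbon), which adds in Michael fashion to the β-carbon of 6 and so forms the bond between the future ketone carbon and the future oxolane C4, and the lactone enolate 8 so generated is intercepted in the same flask by the non-enolisable aldehyde 2 in an aldol addition that forms the bond from the future C3 to the benzylic carbon. The closest known reaction type is the tandem conjugate addition–aldol trapping of lithiated aryl dithioacetals on butenolides and γ-alkoxybutenolides, the established three-component entry to butyrolactone and furofuran lignans. No ring is closed here, the five-membered lactone serving only as a rigid, temporary template. The lactone C4 (future oxolane C4, R) is controlled by the acetal stereocentre C5, whose menthyloxy group blocks one face so that 7 enters anti to it; the lactone C3 (future oxolane C3) is controlled by the very bulky 2-aryl-dithianyl group just installed, the aldehyde approaching the planar enolate anti to it (3,4-trans); the carbinol carbon is not controlled and need not be, since step 6 ionises it. The step needs 1,4- over 1,2-regioselectivity, which the soft delocalised carbanion and the unsubstituted, open β-carbon of the butenolide secure, and it needs C–C trapping to outrun proton transfer and aldol reversal, which the absence of acidic C–H in 2 and the acidic quench at −78 °C secure.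

**Step 5**
Reactants: 9 aldol adduct
Product: 10 (2R,3R)-2-[Ar(hydroxy)methyl]-3-(2-Ar-1,3-dithian-2-yl)butane-1,4-diol (carbinol carbon epimeric)
Conditions: LiAlH4, THF, 0 °C to rt; H2O, aq NaOH, H2O work-up
Reagents that add atoms: none
Why: hydride reduction of a γ-alkoxy-γ-lactone, in which the carbonyl goes to the primary alkoxide and the liberated hemiacetal alkoxide expels menthoxide to an aldehyde that is reduced at once, so the temporary ring, the acetal stereocentre and the auxiliary vanish together while dithiane, benzyl ethers and the two C–H stereocentres stay untouched.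

**Step 6**
Reactants: 10 triol
Product: 11 [(2S,3R,4R)-2-Ar-4-(2-Ar-1,3-dithian-2-yl)oxolan-3-yl]methanol
Conditions: CSA (10 mol %), CH2Cl2, 0 °C to rt, short contact time
Reagents that add atoms: none
Why: acid-catalysed dehydrative cycloetherification (SN1, 5-exo-trig capture of the 4-alkoxybenzyl cation), in which only the benzylic hydroxyl ionises, only the hydroxymethyl on the dithiane-bearing carbon reaches the cation through a five-membered ring (the other would give an oxetane), both carbinol epimers converge on one cation, and C2 is set 2,3-trans (2S) because the aryl group avoids the adjacent hydroxymethyl group and the ether can re-ionise to this more stable isomer.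

**Step 7**
Reactants: 11 dithiane-masked oxolane
Product: 12 O,O'-dibenzylciwujiatone, (2S,3R,4R)
Conditions: MeI (excess), CaCO3, MeCN–H2O (9:1), 45 °C
Reagents that add atoms: water (O)
Why: alkylative dithiane hydrolysis, in which S-methylation makes sulfur a leaving group and the aryl-stabilised thionium ion is captured by water (or first by the cis hydroxymethyl group), while the near-neutral CaCO3 buffer spares the benzylic ether, the benzyl ethers and the epimerisable C4–H next to the new ketone.

**Step 8**
Reactants: 12 O,O'-dibenzylciwujiatone
Product: 13 ciwujiatone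
Conditions: H2 (1 atm), 10% Pd/C, EtOAc, rt, stopped after uptake of two equivalents of H2
Reagents that add atoms: none
Why: catalytic hydrogenolysis of aryl benzyl ethers is faster than reduction of the electron-rich aryl ketone or cleavage of the ring C2–O1 bond, so a neutral aprotic medium and controlled uptake should free both phenols without touching the three stereocentres.

**Compound list**
1 | syringaldehyde | COc1cc(C=O)cc(OC)c1O | starting material
2 | 4-(benzyloxy)-3,5-dimethoxybenzaldehyde | COc1cc(C=O)cc(OC)c1OCc1ccccc1 | intermediate
3 | 2-[4-(benzyloxy)-3,5-dimethoxyphenyl]-1,3-dithiane | COc1cc(C2SCCCS2)cc(OC)c1OCc1ccccc1 | intermediate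
4 | 5-hydroxyfuran-2(5H)-one (racemic lactol) | OC1OC(=O)C=C1 | starting material
5 | (−)-menthol, (1R,2S,5R) | CC(C)[C@@H]1CC[C@@H](C)C[C@H]1O | starting material
6 | (5R)-5-[(1R,2S,5R)-menthyloxy]furan-2(5H)-one | O=C1O[C@@H](O[C@@H]2C[C@H](C)CC[C@H]2C(C)C)C=C1 | intermediate
7 | 2-lithio-2-[4-(benzyloxy)-3,5-dimethoxyphenyl]-1,3-dithiane | [Li]C1(SCCCS1)c1cc(OC)c(OCc2ccccc2)c(OC)c1 | intermediate
8 | lithium enolate of (4R,5R)-4-(2-Ar-1,3-dithian-2-yl)-5-menthyloxy-γ-butyrolactone | [Li]OC1=C[C@@H](C2(SCCCS2)c2cc(OC)c(OCc3ccccc3)c(OC)c2)[C@H](O[C@@H]2C[C@H](C)CC[C@H]2C(C)C)O1 | intermediate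
9 | (3S,4R,5R)-3-[Ar(hydroxy)methyl]-4-(2-Ar-1,3-dithian-2-yl)-5-menthyloxydihydrofuran-2(3H)-one, carbinol carbon epimeric | O=C1O[C@@H](O[C@@H]2C[C@H](C)CC[C@H]2C(C)C)[C@H](C2(SCCCS2)c2cc(OC)c(OCc3ccccc3)c(OC)c2)[C@H]1C(O)c1cc(OC)c(OCc2ccccc2)c(OC)c1 | intermediate
10 | (2R,3R)-2-[Ar(hydroxy)methyl]-3-(2-Ar-1,3-dithian-2-yl)butane-1,4-diol, carbinol carbon epimeric | OC[C@@H]([C@H](CO)C1(SCCCS1)c1cc(OC)c(OCc2ccccc2)c(OC)c1)C(O)c1cc(OC)c(OCc2ccccc2)c(OC)c1 | intermediate
11 | [(2S,3R,4R)-2-Ar-4-(2-Ar-1,3-dithian-2-yl)oxolan-3-yl]methanol | COc1cc(C3(SCCCS3)[C@H]2CO[C@H](c3cc(OC)c(OCc4ccccc4)c(OC)c3)[C@H]2CO)cc(OC)c1OCc1ccccc1 | intermediate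
12 | O,O'-dibenzylciwujiatone, (2S,3R,4R) | COc1cc(C(=O)[C@H]2CO[C@H](c3cc(OC)c(OCc4ccccc4)c(OC)c3)[C@H]2CO)cc(OC)c1OCc1ccccc1 | intermediate
13 | ciwujiatone, (2S,3R,4R) | COc1cc(C(=O)[C@H]2CO[C@H](c3cc(OC)c(O)c(OC)c3)[C@H]2CO)cc(OC)c1O | target

**Step count and risks**
Total step count: 8. Longest linear sequence: 7 (steps 1, 2, 4, 5, 6, 7, 8).

Steps most likely to fail:

1. **Step 4.**
   - Risk: carbanion 7 may attack the lactone carbonyl instead of the β-carbon. The crowded enolate 8 may be trapped incompletely, or the aldolate may revert before the quench.
   - Fallback: it sets out from 3 and 6 and comes back at 9, making the two C–C bonds in separate operations. The conjugate addition alone is run and quenched with AcOH to give the lactone (4R,5R)-4-(2-Ar-1,3-dithian-2-yl)-5-[(1R,2S,5R)-menthyloxy]dihydrofuran-2(3H)-one F1, which is purified. F1 is then re-enolised with LiN(i-Pr)2 in THF at −78 °C, transmetallated with ZnCl2 to a less basic enolate whose zinc aldolate resists reversal, and treated with 2. The dithianyl group again directs the aldehyde to the anti face, giving 9.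

2. **Step 6.**
   - Risk: the electron-rich ring on the dithiane carbon may attack the benzylic cation in a six-membered Friedel–Crafts closure that competes with ether formation. Facial control at C2 may also be poor if the reaction is stopped too early.
   - Fallback: it sets out from 10 and comes back at 12 by inverting the order of unmasking and ring closure. MeI/CaCO3 in aqueous MeCN first gives the keto triol (2R,3R)-1-Ar-3-[Ar(hydroxy)methyl]-4-hydroxy-2-(hydroxymethyl)butan-1-one F2 (expected to rest partly as a cyclic hemiketal). Its neighbouring ring is now an aroyl arene, deactivated toward electrophilic attack. Catalytic CSA in CH2Cl2 at 0 °C then closes the oxolane through the same benzylic cation and gives 12 directly.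

3. **Step 8.**
   - Risk: sulfur residues may poison the catalyst. The aryl ketone may be over-reduced, or the ring C2–O1 benzylic bond may undergo hydrogenolysis.
   - Fallback: it sets out from 12 and comes back at 13 with a non-reductive Lewis-acid dealkylation. BCl3 and pentamethylbenzene in CH2Cl2 at −78 °C take the benzyl groups off the oxygen flanked by two methoxy groups as benzyl cations. The arene scavenges these cations, and a methanol quench follows. No new compound is made on this way (F0).

**Further compounds**
F1 | step 4 | (4R,5R)-4-(2-Ar-1,3-dithian-2-yl)-5-[(1R,2S,5R)-menthyloxy]dihydrofuran-2(3H)-one | O=C1O[C@@H](O[C@@H]2C[C@H](C)CC[C@H]2C(C)C)[C@H](C2(SCCCS2)c2cc(OC)c(OCc3ccccc3)c(OC)c2)C1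
F2 | step 6 | (2R,3R)-1-Ar-3-[Ar(hydroxy)methyl]-4-hydroxy-2-(hydroxymethyl)butan-1-one, carbinol carbon epimeric | OC[C@@H]([C@H](CO)C(=O)c1cc(OC)c(OCc2ccccc2)c(OC)c1)C(O)c1cc(OC)c(OCc2ccccc2)c(OC)c1
F0 | step 8 | none | none
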